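The pitfall in the two earlier runs was to read the flat end of dawn as a stable target, for spring, with the same 0.22 M of starting material and the same 50 s feed, fell from 22.2% at 1.00 min to 14.9% at 3.00 min, while dawn stood at 67.2% and then 66.7%.

| setting | spring | dawn | violet | green | amber | blue | ochre | grey |
|---|---|---|---|---|---|---|---|---|
| starting material | 0.22 M | 0.22 M | 0.22 M | 0.22 M | 0.22 M | 0.22 M | 0.22 M | 0.22 M |
| reagent | 0.26 equiv (fed, over 50 s) | 1.6 equiv (fed, over 50 s) | 0.430 equiv (fed, over 50 s) | 0.870 equiv (fed, over 50 s) | 0.650 equiv (fed, over 50 s) | 1.30 equiv (fed, over 50 s) | 0.330 equiv (fed, over 50 s) | 2.00 equiv (fed, over 50 s) |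
| remark | run made earlier | run made earlier |  |  |  |  |  |  |
| time |  |  | 4.0 min | 4.0 min | 4.0 min | 4.0 min | 4.0 min | 4.0 min |

| run | time / min | target / % |
|---|---|---|
| spring | 0.250 | 3.4 |
| spring | 0.333 | 4.8 |
| spring | 0.667 | 14.7 |
| spring | 1.00 | 22.2 |
| spring | 1.50 | 19.2 |
| spring | 3.00 | 14.9 |
| dawn | 0.250 | 22.6 |
| dawn | 0.333 | 32.1 |
| dawn | 0.667 | 57.6 |
| dawn | 1.00 | 66.5 |
| dawn | 1.50 | 67.2 |
| dawn | 3.00 | 66.7 |

(scatter of a reading: 1 percentage point)

* the flasks by amount of target, in percent of the starting material charged, highest first, at 4.0 min (violet / green / amber / blue / ochre / grey)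
* the amount of target, in percent of the starting material charged of the flask you put first, at 4.0 min
* the amount of target, in percent of the starting material charged of the flask you put last, at 4.0 min

- a reading or a percentage of target counts all its forms, free or not

So I followed one molecule of target and asked for its chances at one fork, to stay or to be lost to something that spring had kept and dawn had apparently used up. I guessed this was leftover starting material. If one reagent serves one starting material, reagent was the limiting reagent in spring, which kept roughly 74.0% of its starting material. Spring's readings gave a loss of 0.199 min⁻¹, and dividing this by that share gave the bite, the fractional loss of target per minute for each whole charge of starting material left: 0.269 min⁻¹.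

Ochre is spring's near neighbour, with 0.330 equiv of reagent against 0.26 equiv. Scaling spring's reading by the reagent charged gave ochre about 28.2% at 1.00 min. Its extra reagent leaves less starting material, so I reckoned its loss slower than spring's, 0.181 min⁻¹ against 0.199 min⁻¹. Over the 3.00 min up to the asked time, that left ochre 16.4%. For the top of the order I had dawn's plateau to go by.

The forecast gave grey > blue > green > amber > violet > ochre, with 69% first and 16% last, and held that “excess reagent is harmless”.

The flasks came out as blue > grey > green > amber > violet > ochre, with blue at 70.4% and ochre at 17.7%.

    starting material + reagent → target (k = 0.740 L mol⁻¹ s⁻¹)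
    starting material + 2 reagent → side product A (k = 6.30 L² mol⁻² s⁻¹)
    crystals ⇌ target, rate k3*(cs3 - [target]) while solid is left; crystals form when [target] > cs3 (solubility = 0.160 M, k = 0.260 s⁻¹)
    starting material + target → side product B (k = 0.0170 L mol⁻¹ s⁻¹)

At 4.00 min ochre still held 57.5% of its starting material, with 0% of its reagent left and 22.8% standing as side product B, which counts two in every percentage. I put the bite of 0.269 min⁻¹ to a further flask, like blue but with 0.520 equiv of reagent, and reckoned 30.1%; that flask stood at 29.8%, with 39.4% of its starting material left.

The numbers in the tables are calculated with made-up constants.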